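20 mM of solid D and 50.0 mM of J stand in one stirred flask. D dissolves to E, E takes up J to give E.J, and J also decays by itself to X.

D 20 mM; J 50.0 mM; time 5.0 d

* why nothing more happens at 5.0 d, or that something still does (for what has run out or reacted, a solid counts together with what of it has only dissolved) (it is still moving / all of D has reacted / J has run out first)
* amount of E.J at 5.0 d, in percent of the D charged

- D is a solid; its amount is given per volume of the solution
- at the start none of D is in solution
- what has only dissolved of D counts as not reacted
- the reaction counts as stopped when no species that holds the D changes by six tenths of a point or more over the second half of the time
- run time (flask): 5.0 d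

Which numbers must be known well? Follow one molecule of J: it either decays or meets E.

The time need not be exact: the half-life of J by decay is 0.16 h, far shorter than the 5.0 d of the run. How well k1 must be known is less plain: at the start J takes up dissolved E at 5.00 /min, far above the dissolution coefficient 0.051 /min, so dissolving is then the rate-limiting step. The reckoning below carries that opening state on through the whole life of J, and so leaves k1 out. While solid is left, the charge of D is merely the divisor of the percentage.

The solubility, k3 and k2 do matter. Dissolving has a ceiling rate, k3 times the solubility, reached with E near zero. J is thus lost to E.J at that ceiling and to X in proportion to its amount. The balance amount of J, the ceiling rate divided by k2, at which both ways of losing J go equally fast, stands before the logarithm below, while the charge of J stands inside it: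

amount of E.J = balance amount × ln(1 + charge of J / balance amount)

The ceiling is 0.122 mM/min and the balance amount 1.68 mM, so a molecule of J starts with a chance of 3.25 % of ending in E.J. The line gives 5.75 mM, or 28.7 % of the D charged.

At the ceiling, J lasts 47.0 min, while the solid would last 163 min, so the first event is: J has run out first.

The forecast gives J has run out first and 24.5 %, between 22.5 % and 26.5 %, from a “rough stepwise integration in ln[J]”.

The simulation gives J has run out first, with 0 % of J left, and 24.4 % of E.J.

    E + J → E.J (k1 = 100 /M/min)
    J → X (k2 = 0.073 /min)
    D ⇌ E, rate k3*(cs3 - [E]) while solid is left; crystals form when [E] > cs3 (cs3 = 2.4 mM, k3 = 0.051 /min)

The reckoned yield stands 4.3 percentage points above the simulated one, and dissolved E reads 12.0 % of the D charged at 0.500 d, where the ceiling took it as near zero. The neighbour charged with 12 mM of J, 0.600 equiv to D, has the same balance amount, and the same line gives it 17.6 % of E.J. That neighbour keeps 0 % of its J and ends with 13.5 % of E.J.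

(The numbers are made up.)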